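## Analysis of the target

The target (14) is a methylene-bridged dimer of two acylphloroglucinol-derived units. Ring A is a 2-propanoyl-4,4-dimethylcyclohexadienone of the filicinic acid type, an enolised β-triketone whose C6 carries the bridge. Ring B is a hexasubstituted benzene which, in chromene numbering, carries hydroxyl groups at C5 and C7, the bridge CH2 at C6 and a propanoyl group at C8. It is fused through C4a and C8a to ring C, a 2,2-dimethyl-2H-pyran (O1, C2 with two methyl groups, C3=C4). There is no stereocentre. The only stereochemical element is the C3=C4 alkene, which the ring forces to be cis, so the problem is purely one of regiochemistry on ring B: O1 must lie ortho to the propanoyl group and para to the bridge. The sensitive parts are the chromene (an allylic, benzylic ether that ionises or oligomerises under strong acid), the one-carbon bridge between two electron-rich rings (prone to cleavage and scrambling through quinone-methide pathways) and the free phenols and enols. The difficulty is therefore to tell apart the three oxygens of a phloroglucinol nucleus and to bring in the acid-labile elements late and under mild conditions. The strategy rests on C3=C4, the only isolated alkene. Cutting it leaves a vinyl group on C4a and a 1,1-dimethylallyl ether on O1, two terminal alkenes held ortho to each other. The oxygen that has to carry the allyl group is the one para to C6, so a formyl group at C6 can single it out by acidity and later become the bridge carbon.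

## Retrosynthetic reasoning

**14 to 9 and 12.** The bond between the bridge carbon and C6 of ring A is cut, with the bridge carbon kept on ring B as the formyl carbon of 9. Ring A then comes from 12, whose only unsubstituted ring carbon is a strongly nucleophilic enol position. Using an aldehyde already attached to ring B fixes which two positions are joined; a free one-carbon electrophile bridging two nucleophiles would give homodimers as well. The forward reaction must condense 9 with 12 to the alkylidene 13 and reduce it in the same flask, under conditions mild enough for the chromene and the bridge.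

**9 to 8.** The C8–acyl bond is cut next. The propanoyl group cannot be present earlier, because a second carbonyl on ring B would erase the acidity difference between the hydroxyl groups on which the ether formation depends. It should not come later either: a coupled product without it would have an unprotected, very electron-rich ring B next to the labile bridge. In 8 the only free ring carbon is C8, so the forward acylation has no regiochemical choice.

**8 to 7.** The C3=C4 bond is cut to give the vinyl group on C4a and the 1,1-dimethylallyl ether on O1 of 7. This is chosen over any C–O or C–C disconnection of ring C because it removes the ring in one step without touching the substitution pattern of ring B. The forward step needs only a ruthenium alkylidene catalyst at mild temperature, and it must close the ring before the tertiary allyl ether can rearrange.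

**7 to 3 and 6.** The O1–C2 bond is cut. A tertiary ether cannot be made by direct displacement, so the forward step uses a zerovalent palladium catalyst to turn the carbonate 6 into a dimethylallyl cation equivalent that the phenoxide captures at its substituted end. Of the three hydroxyl groups of 3, the one para to the formyl group is a vinylogous carboxylic acid and clearly the most acidic. The two ortho hydroxyls share the hydrogen bond to the formyl oxygen and are weaker acids. Selectivity therefore comes from acidity, with one equivalent of base released per equivalent of 6. The carbonate 6 is made from the alcohol 4 through its alkoxide 5.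

**3 to 2 to 1.** The C4a–vinyl bond is cut to the aryl iodide 2, and the C–I bond is traced back to 1. The two free ring carbons of 1 are equivalent, so mono-iodination gives a single isomer. The vinyl group must be in place before the allyl ether, since a zerovalent palladium catalyst would re-ionise that ether during a cross-coupling.

**12 to 10.** The two methyl groups on C4 of ring A are cut off, leading to the commercial acylphloroglucinol 10. The forward step is a double C-methylation at one ring carbon, passing through the mono-methyl compound 11 and ending in the dearomatised triketone.

## Alternatives that were turned down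

**Alternative 1:** Benzene ring B is itself assembled, by cutting C8a–C4a and C5–C6 (the C8–C8a bond then comes from an electrocyclisation). In the forward direction 3-ethoxy-2-methylcyclobut-2-en-1-one A2 is heated with the prenyl siloxyalkyne A3. Four-electron ring opening to a vinylketene, [2+2] addition to the ynol ether, a second ring opening and a six-electron closure give the phenol A1.
- For it: one operation delivers a benzene in which every position is differentiated (free OH at C8a, silyl ether at C5, ethyl ether at C7, prenyl at C4a), with regiochemistry dictated by the polarity of ketene and ynol ether. On regiocontrol of ring B it is stronger than the chosen route, which depends on an acidity difference between phenols.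
- Against it: A1 is far from the target. The C6 methyl group must be functionalised at the benzylic position to make the bridge, next to a prenyl or chromene alkene on an electron-rich ring. The ethyl ether must be cleaved with a strong Lewis acid. The prenyl phenol must be cyclised oxidatively and C8 acylated. Neither A2 nor A3 is a catalogue compound.
- Comparison: the chosen route buys ring B with its three oxygens in place and the C6 carbon already at the aldehyde level, which saves many steps.

**Alternative 2:** Ring C is cut at C8a–O1 and C4a–C4 at once. In the forward direction CsF releases the 4a,8a-aryne from the silyl aryl triflate A5. The aryne adds the carbonyl group of 3-methylbut-2-enal A6, the benzoxete opens to an ortho-quinone methide, and oxa-electrocyclisation gives the chromene A4.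
- For it: two bonds and the ring are formed at room temperature without a transition metal. The C5 alkoxy group should steer the oxygen to the distal aryne carbon, which is the required C8a. Acid hydrolysis of A4 would give 8, so the end-game would be the same. As a ring-C construction it is at least as direct as metathesis.
- Against it: A5 is a pentasubstituted arene whose preparation (protection, ortho-halogenation, silyl migration, triflation) takes more steps than the whole path to 8 in the chosen route. Aryne–enal annulations also compete with ene and cycloaddition pathways, and the bulky flanking groups do not help.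
- Comparison: the chosen route reaches the same chromene aldehyde unprotected, from a commercial aldehyde, with O1 already on the ring.

**Alternative 3:** The aryl C8a–O1 bond is cut. In the forward direction Pd(OAc)2, a bulky di-tert-butylbiarylphosphine and Cs2CO3 couple the Z-configured tertiary alcohol with the neighbouring aryl bromide of A8 to give A7.
- For it: the position of O1 is fixed by the bromide and not by relative acidity, so regiocontrol is better than in the chosen route. A tertiary alkoxide has no hydrogen on the carbinol carbon, so β-hydride elimination cannot compete.
- Against it: A8 needs a Z-alkene on a tetrasubstituted bromoarene, which means alkynylation, semi-hydrogenation and a second halogen to differentiate. Its Z-allylic tertiary alcohol ionises easily. The phenols have to be masked as methyl ethers for the coupling, so A7 must lose two methyl groups under strongly Lewis acidic conditions, next to the chromene and the aldehyde, before it reaches 8.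
- Comparison: the chosen route needs no protecting group at all, so it is shorter and avoids that deprotection.

Key step: step 5

Remark on the chemistry: ring A is written as the dienol tautomer of the given SMILES; the other tautomers of this β-triketone are treated as the same compound.

## Route

Step 1
Reactants: 1 2,4,6-trihydroxybenzaldehyde
Product: 2 2,4,6-trihydroxy-3-iodobenzaldehyde
Conditions: NIS (1.0 equiv), DMF, −20 to 0 °C, dark
Reagents that add atoms: N-iodosuccinimide, O=C1CCC(=O)N1I
Why: Electrophilic aromatic iodination; the two free ring carbons of 1 are equivalent and each is activated by three hydroxyl groups, so one equivalent of a mild iodonium source at low temperature should stop at the mono-iodide, the first iodine slowing a second substitution.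

Step 2
Reactants: 2 2,4,6-trihydroxy-3-iodobenzaldehyde
Product: 3 2,4,6-trihydroxy-3-vinylbenzaldehyde
Conditions: CH2=CHBF3K (1.3 equiv), PdCl2(dppf) (5 mol%), Et3N, n-PrOH/H2O, 80 °C, degassed
Reagents that add atoms: potassium vinyltrifluoroborate, [K+].C=C[B-](F)(F)F
Why: Suzuki–Miyaura cross-coupling; zerovalent palladium formed from the divalent palladium precatalyst inserts into the only C–I bond, the vinyl group is transferred from the slowly hydrolysed trifluoroborate, and reductive elimination gives the styrene. Free iodophenols and aryl aldehydes are accepted under amine-base conditions.

Step 3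
Reactants: 4 2-methylbut-3-en-2-ol
Product: 6 tert-butyl 2-methylbut-3-en-2-yl carbonate, via lithium 2-methylbut-3-en-2-olate 5 (not isolated)
Conditions: n-BuLi, THF, 0 °C; then Boc2O, 0 °C to rt; H2O work-up
Reagents that add atoms: di-tert-butyl dicarbonate, CC(C)(C)OC(=O)OC(=O)OC(C)(C)C; n-butyllithium, [Li]CCCC (lithium of 5 only)
Why: Alkoxycarbonylation of a tertiary alkoxide; the hindered alcohol is deprotonated first so that it attacks the dicarbonate cleanly, and the expelled tert-butyl carbonate ion breaks down to tert-butoxide and CO2.

Step 4
Reactants: 3 2,4,6-trihydroxy-3-vinylbenzaldehyde; 6 tert-butyl 2-methylbut-3-en-2-yl carbonate (1.1 equiv)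
Product: 7 2,6-dihydroxy-4-(2-methylbut-3-en-2-yloxy)-3-vinylbenzaldehyde
Conditions: Pd(PPh3)4 (5 mol%), THF, 4 Å MS, 0 °C
Reagents that add atoms: none
Why: Decarboxylative Tsuji–Trost O-allylation (reverse prenylation of a phenol); zerovalent palladium ionises 6 to a 1,1-dimethyl-π-allyl palladium cation, CO2 and tert-butoxide, which removes the most acidic proton of 3, that of the hydroxyl para to the formyl group. The phenoxide attacks the more substituted allyl terminus under kinetic control, and because only one equivalent of base is generated the less acidic ortho hydroxyls should stay protonated.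

Step 5
Reactants: 7 2,6-dihydroxy-4-(2-methylbut-3-en-2-yloxy)-3-vinylbenzaldehyde
Product: 8 5,7-dihydroxy-2,2-dimethyl-2H-chromene-6-carbaldehyde
Conditions: RuCl2(=CHPh)(PCy3)(H2IMes) (second-generation Grubbs catalyst, 5 mol%), CH2Cl2 (0.01 M), 40 °C, argon sweep
Reagents that add atoms: none
Why: Ring-closing olefin metathesis: the ruthenium benzylidene first exchanges onto the styrenyl vinyl group of 7, the less hindered of the two terminal alkenes because the ether alkene sits beside a quaternary carbon. The new alkylidene adds to the 1,1-dimethylallyl alkene in a [2+2] step, and cycloreversion of the ruthenacyclobutane gives the C3=C4 bond of 8 and a ruthenium methylidene, which loads onto the next molecule of 7 with loss of ethylene. The closest known reaction type is the ring-closing metathesis of ortho-vinylaryl allyl and 1,1-dimethylallyl ethers to 2H-chromenes with this catalyst class. Ring C closes as a six-membered ring by joining two alkene termini held ortho on the benzene ring, so the new alkene can only be cis and no stereocentre is formed. The selectivity required is cyclisation over intermolecular metathesis and over the thermal [3,3] shift of the tertiary allyl group to the free ring carbon C5 of 7. High dilution and the gem-dimethyl group, which turns the ether alkene towards the vinyl group, favour cyclisation, and a bath at 40 °C lies well below the temperature at which such ethers rearrange. The quaternary C2 also leaves no allylic hydrogen, so ruthenium hydride species cannot isomerise the ether alkene. The aldehyde and the phenols are tolerated by this catalyst class, and sweeping out ethylene makes the closure irreversible.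

Step 6
Reactants: 8 5,7-dihydroxy-2,2-dimethyl-2H-chromene-6-carbaldehyde
Product: 9 5,7-dihydroxy-2,2-dimethyl-8-propanoyl-2H-chromene-6-carbaldehyde
Conditions: (EtCO)2O (2 equiv), BF3·OEt2 (3 equiv), CH2Cl2, 0 °C to rt; aq. NaOAc work-up
Reagents that add atoms: propionic anhydride, CCC(=O)OC(=O)CC
Why: Friedel–Crafts C-acylation of a phloroglucinol-type ring; C8 is the only unsubstituted aromatic carbon of 8 and lies ortho to O1 and the 7-hydroxyl and para to the 5-hydroxyl, so the site is fixed. The formyl group lowers the nucleophilicity of the chromene alkene enough that the arene carbon should react first, and the new ketone is stabilised by chelation to the 7-hydroxyl.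

Step 7
Reactants: 10 flopropione (1-(2,4,6-trihydroxyphenyl)propan-1-one)
Product: 12 3,5-dihydroxy-4,4-dimethyl-2-propanoylcyclohexa-2,5-dien-1-one (propionylfilicinic acid), via 2,4,6-trihydroxy-3-methylpropiophenone 11 (not isolated)
Conditions: NaOMe (4 equiv), MeI (2.2 equiv), MeOH, 0 °C to rt; then aq. HCl
Reagents that add atoms: iodomethane, CI
Why: Double C-alkylation of a phloroglucinol polyanion; the ring carbon that has taken the first methyl group is the more electron-rich enolate carbon and takes the second, which dearomatises the ring to the gem-dimethyl triketone. Over- and under-methylated by-products are expected and are removed by crystallisation or chromatography on this side branch.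

Step 8
Reactants: 9 5,7-dihydroxy-2,2-dimethyl-8-propanoyl-2H-chromene-6-carbaldehyde; 12 propionylfilicinic acid
Product: 14 6-[(5,7-dihydroxy-2,2-dimethyl-8-propanoyl-2H-chromen-6-yl)methyl]-3,5-dihydroxy-4,4-dimethyl-2-propanoylcyclohexa-2,5-dien-1-one, via arylidene triketone 13 (not isolated)
Conditions: L-proline (20 mol%), Hantzsch ester (diethyl 2,6-dimethyl-1,4-dihydropyridine-3,5-dicarboxylate, 1.2 equiv), CH2Cl2, rt
Reagents that add atoms: none
Why: Organocatalytic three-component reductive alkylation (Knoevenagel condensation followed by transfer hydrogenation); proline activates the formyl group of 9 as an iminium ion, the free enol carbon of 12 adds, and loss of the amine gives 13. This alkylidene triketone, an ortho-quinone methide in character, should accept hydride from the dihydropyridine at the exocyclic carbon faster than it adds a second molecule of 12, and no stereocentre is created.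

## Compound list

1 | 2,4,6-trihydroxybenzaldehyde | O=Cc1c(O)cc(O)cc1O | starting material
2 | 2,4,6-trihydroxy-3-iodobenzaldehyde | O=Cc1c(O)cc(O)c(I)c1O | intermediate
3 | 2,4,6-trihydroxy-3-vinylbenzaldehyde | O=Cc1c(O)cc(O)c(C=C)c1O | intermediate
4 | 2-methylbut-3-en-2-ol | CC(C)(O)C=C | starting material
5 | lithium 2-methylbut-3-en-2-olate | [Li+].[O-]C(C)(C)C=C | intermediate
6 | tert-butyl 2-methylbut-3-en-2-yl carbonate | CC(C)(C)OC(=O)OC(C)(C)C=C | intermediate
7 | 2,6-dihydroxy-4-(2-methylbut-3-en-2-yloxy)-3-vinylbenzaldehyde | O=Cc1c(O)cc(OC(C)(C)C=C)c(C=C)c1O | intermediate
8 | 5,7-dihydroxy-2,2-dimethyl-2H-chromene-6-carbaldehyde | O=Cc1c(O)cc2OC(C)(C)C=Cc2c1O | intermediate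
9 | 5,7-dihydroxy-2,2-dimethyl-8-propanoyl-2H-chromene-6-carbaldehyde | CCC(=O)c1c(O)c(C=O)c(O)c2C=CC(C)(C)Oc12 | intermediate
10 | flopropione, 1-(2,4,6-trihydroxyphenyl)propan-1-one | CCC(=O)c1c(O)cc(O)cc1O | starting material
11 | 2,4,6-trihydroxy-3-methylpropiophenone | CCC(=O)c1c(O)cc(O)c(C)c1O | intermediate
12 | 3,5-dihydroxy-4,4-dimethyl-2-propanoylcyclohexa-2,5-dien-1-one (propionylfilicinic acid) | CCC(=O)C1=C(O)C(C)(C)C(O)=CC1=O | intermediate
13 | 2-[(5,7-dihydroxy-2,2-dimethyl-8-propanoyl-2H-chromen-6-yl)methylidene]-5-hydroxy-6,6-dimethyl-4-propanoylcyclohex-4-ene-1,3-dione (geometry of the exocyclic alkene not controlled; both forms are reduced to 14) | CCC(=O)C1=C(O)C(C)(C)C(=O)C(=Cc2c(O)c3C=CC(C)(C)Oc3c(C(=O)CC)c2O)C1=O | intermediate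
14 | 6-[(5,7-dihydroxy-2,2-dimethyl-8-propanoyl-2H-chromen-6-yl)methyl]-3,5-dihydroxy-4,4-dimethyl-2-propanoylcyclohexa-2,5-dien-1-one | CCC(=O)C1=C(O)C(C)(C)C(O)=C(Cc2c(O)c3c(c(C(=O)CC)c2O)OC(C)(C)C=C3)C1=O | target

## Step count and risks

Total step count: 8. Longest linear sequence: 6 steps (steps 1, 2, 4, 5, 6 and 8); steps 3 and 7 are one-step side branches.

**Step 5 (key step).**
- Risk: arrest of the catalyst. Once ruthenium has loaded onto the styrene, the phenol next to the vinyl group or the ether oxygen can chelate the metal and hold it as an unreactive benzylidene. A slow closure would then leave time for the [3,3] migration of the dimethylallyl group to the free ring carbon.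
- Fallback: from 7, both phenols are acetylated (Ac2O, pyridine, DMAP, 0 °C) to give 2-formyl-5-(2-methylbut-3-en-2-yloxy)-4-vinyl-1,3-phenylene diacetate F1, which has no free hydroxyl to bind ruthenium and a less electron-rich ring. Metathesis with RuCl2(=CHPh)(PCy3)(H2IMes) in CH2Cl2 at 40 °C should give 6-formyl-2,2-dimethyl-2H-chromene-5,7-diyl diacetate F2, and methanolysis (K2CO3, MeOH, 0 °C) returns to the route at 8.

**Step 4.**
- Risk: loss of site and regiocontrol in the allylation. This can be alkylation of a second hydroxyl, attack through the free ring carbon of the phloroglucinol nucleus, or re-ionisation of the tertiary ether by palladium and drift to the linear prenyl ether.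
- Fallback: from 3, the ether oxygen is alkylated with 3-chloro-3-methylbut-1-yne under copper catalysis (CuCl2 5 mol%, DBU, MeCN, 0 °C). This is strictly O-selective and cannot give a linear isomer, and should give 2,6-dihydroxy-4-(2-methylbut-3-yn-2-yloxy)-3-vinylbenzaldehyde F3. Semi-hydrogenation of the terminal alkyne (H2, Pd/CaCO3 poisoned with Pb(OAc)2, quinoline, EtOAc, stopped after one equivalent) returns to the route at 7.

**Step 6.**
- Risk: acid-induced oligomerisation of the chromene alkene, attack of the acylium ion at C3 instead of C8, or stalling at O-acylation because the formyl group deactivates the ring.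
- Fallback: from 8, iodination at the only free ring carbon (NIS, DMF, 0 °C) gives 5,7-dihydroxy-8-iodo-2,2-dimethyl-2H-chromene-6-carbaldehyde F4. Stille coupling with tributyl(1-ethoxyprop-1-en-1-yl)stannane (ethoxy and methyl cis; Pd(PPh3)4, CuI, dioxane, 90 °C) gives 8-[(Z)-1-ethoxyprop-1-en-1-yl]-5,7-dihydroxy-2,2-dimethyl-2H-chromene-6-carbaldehyde F5. Hydrolysis of the enol ether (1 M HCl, THF, rt) returns to the route at 9, with the ketone introduced under near-neutral conditions.

**Step 8.**
- Risk: addition of a second molecule of 12 to the alkylidene before hydride transfer, slow iminium formation at the doubly ortho-substituted formyl group, or cyclodehydration of a phenol of ring B onto a carbonyl of ring A.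
- Fallback: from 9, reductive amination (Me2NH, NaBH(OAc)3, ClCH2CH2Cl, rt) gives the phenolic Mannich base 1-{6-[(dimethylamino)methyl]-5,7-dihydroxy-2,2-dimethyl-2H-chromen-8-yl}propan-1-one F6. Heating F6 with 12 in dioxane at 100 °C expels the amine to give the transient ortho-quinone methide 7-hydroxy-2,2-dimethyl-6-methylidene-8-propanoyl-2H-chromen-5(6H)-one F7, which is captured by the enol carbon of 12 and returns to the route at 14. No reducing agent is present when the C–C bond forms.

**Step 2.**
- Risk: slow oxidative addition into the iodide of a ring that is largely present as an electron-rich phenoxide, with protodeiodination taking over, and polymerisation of the ortho-hydroxystyrene product on isolation.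
- Fallback: from 2, peracetylation (Ac2O, pyridine, DMAP) gives 2-formyl-4-iodobenzene-1,3,5-triyl triacetate F8. A neutral Stille coupling with tributyl(vinyl)stannane (Pd(PPh3)4, toluene, 80 °C) gives 2-formyl-4-vinylbenzene-1,3,5-triyl triacetate F9, which can be stored. Methanolysis (K2CO3, MeOH, 0 °C) just before step 4 returns to the route at 3.

## Further compounds

F1 | step 5 | 2-formyl-5-(2-methylbut-3-en-2-yloxy)-4-vinyl-1,3-phenylene diacetate | O=Cc1c(OC(C)=O)cc(OC(C)(C)C=C)c(C=C)c1OC(C)=O
F2 | step 5 | 6-formyl-2,2-dimethyl-2H-chromene-5,7-diyl diacetate | O=Cc1c(OC(C)=O)cc2OC(C)(C)C=Cc2c1OC(C)=O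
F3 | step 4 | 2,6-dihydroxy-4-(2-methylbut-3-yn-2-yloxy)-3-vinylbenzaldehyde | O=Cc1c(O)cc(OC(C)(C)C#C)c(C=C)c1O
F4 | step 6 | 5,7-dihydroxy-8-iodo-2,2-dimethyl-2H-chromene-6-carbaldehyde | O=Cc1c(O)c(I)c2OC(C)(C)C=Cc2c1O
F5 | step 6 | 8-[(Z)-1-ethoxyprop-1-en-1-yl]-5,7-dihydroxy-2,2-dimethyl-2H-chromene-6-carbaldehyde | CCO/C(=C\C)c1c(O)c(C=O)c(O)c2C=CC(C)(C)Oc12
F6 | step 8 | 1-{6-[(dimethylamino)methyl]-5,7-dihydroxy-2,2-dimethyl-2H-chromen-8-yl}propan-1-one | CCC(=O)c1c(O)c(CN(C)C)c(O)c2C=CC(C)(C)Oc12
F7 | step 8 | 7-hydroxy-2,2-dimethyl-6-methylidene-8-propanoyl-2H-chromen-5(6H)-one | CCC(=O)C1=C(O)C(=C)C(=O)C2=C1OC(C)(C)C=C2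
F8 | step 2 | 2-formyl-4-iodobenzene-1,3,5-triyl triacetate | O=Cc1c(OC(C)=O)cc(OC(C)=O)c(I)c1OC(C)=O
F9 | step 2 | 2-formyl-4-vinylbenzene-1,3,5-triyl triacetate | O=Cc1c(OC(C)=O)cc(OC(C)=O)c(C=C)c1OC(C)=O
A1 | alternative 1 | 5-ethoxy-4-methyl-2-(3-methylbut-2-en-1-yl)-3-(triisopropylsilyloxy)phenol | CCOc1cc(O)c(CC=C(C)C)c(O[Si](C(C)C)(C(C)C)C(C)C)c1C
A2 | alternative 1 | 3-ethoxy-2-methylcyclobut-2-en-1-one | CCOC1=C(C)C(=O)C1
A3 | alternative 1 | triisopropyl[(5-methylhex-4-en-1-yn-1-yl)oxy]silane | CC(C)=CCC#CO[Si](C(C)C)(C(C)C)C(C)C
A4 | alternative 2 | 6-(1,3-dioxolan-2-yl)-5,7-bis(methoxymethoxy)-2,2-dimethyl-2H-chromene | COCOc1cc2OC(C)(C)C=Cc2c(OCOC)c1C1OCCO1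
A5 | alternative 2 | 4-(1,3-dioxolan-2-yl)-3,5-bis(methoxymethoxy)-2-(trimethylsilyl)phenyl trifluoromethanesulfonate | COCOc1cc(OS(=O)(=O)C(F)(F)F)c([Si](C)(C)C)c(OCOC)c1C1OCCO1
A6 | alternative 2 | 3-methylbut-2-enal | CC(C)=CC=O
A7 | alternative 3 | 5,7-dimethoxy-2,2-dimethyl-2H-chromene-6-carbaldehyde | COc1cc2OC(C)(C)C=Cc2c(OC)c1C=O
A8 | alternative 3 | 4-bromo-3-[(Z)-3-hydroxy-3-methylbut-1-en-1-yl]-2,6-dimethoxybenzaldehyde | COc1cc(Br)c(/C=C\C(C)(C)O)c(OC)c1C=O
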